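**Assumptions (one line each).** Kuwanon T has no stereocentres, and its two prenyl alkenes have no E/Z issue, so "single enantiomer" is moot and no stereocontrol is needed. 5-Bromoresorcinol, resorcinol, prenyl bromide, NIS and the other reagents are commercial. MOM ethers serve as the only protecting group set, so there is a single global deprotection at the end.

## Retrosynthesis
- Kuwanon T (19) comes from global MOM removal of the tetra-MOM flavone 18.
- The central bold disconnection is the pyranone ring. One Pd-catalysed carbonylative heteroannulation of o-iodophenol 16, CO and the internal aryl/prenyl alkyne 10 forms C4a–C4, C3–C4 and O1–C2 together. Both aromatic rings and both prenyl groups are already in place, and the A and B rings are not made in this step.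
- Alkyne 10 comes from Sonogashira coupling of aryl iodide 7 with prenylacetylene 9. Iodide 7 comes from resorcinol by bis-MOM protection, ortho-lithiation between the two OMOM groups with prenylation, then iodination.
- Phenol 16 comes from 5-bromoresorcinol by bis-MOM protection, Br→OH conversion and ortho-iodination.

## Forward route

**Step 1**
Reactants: 1 resorcinol; 2 chloromethyl methyl ether (MOMCl)
Product: 3 1,3-bis(methoxymethoxy)benzene
Conditions: NaH (2.2 equiv), THF/DMF, 0 °C→rt; then MOMCl (2.3 equiv)
Reagents that add atoms: MOMCl, COCCl
Why: Williamson-type O-alkylation gives the bis-MOM ether, which is a strong ortho-directing group set for step 2.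

**Step 2**
Reactants: 3; 4 prenyl bromide
Product: 5 2-prenyl-1,3-bis(methoxymethoxy)benzene
Conditions: n-BuLi (1.05 equiv), THF, 0 °C, 2 h; then CuI (10 mol%), prenyl bromide, –20 °C→rt
Reagents that add atoms: prenyl bromide, CC(C)=CCBr
Why: Directed ortho-metalation occurs at C2, between the two OMOM groups. The Cu-catalysed SN2 alkylation puts the normal prenyl (α) group on the carbon, not the γ/reverse prenyl group. The prenyl group is thus installed between the two oxygens, as required for C-3′.

**Step 3**
Reactants: 5; 6 N-iodosuccinimide (NIS)
Product: 7 1-iodo-2,4-bis(methoxymethoxy)-3-(3-methylbut-2-en-1-yl)benzene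
Conditions: NIS (1.05 equiv), MeCN, 0 °C→rt, dark
Reagents that add atoms: NIS, O=C1CCC(=O)N1I
Why: Electrophilic aromatic iodination at C4 (ortho to one OMOM, para to the other). The very electron-rich resorcinol diether reacts much faster than the isolated trisubstituted alkene.

**Step 4**
Reactants: 8 ethynylmagnesium bromide; 4 prenyl bromide
Product: 9 prenylacetylene (5-methylhex-4-en-1-yne)
Conditions: HC≡CMgBr (1.5 equiv, THF), CuI (10 mol%), prenyl bromide, THF, 0 °C→rt; isolate by careful distillation (volatile)
Reagents that add atoms: ethynylmagnesium bromide, C#C[Mg]Br; prenyl bromide, CC(C)=CCBr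
Why: Cu-catalysed SN2 coupling of an alkynyl Grignard with an allylic bromide gives the linear (α) product.

**Step 5**
Reactants: 7; 9
Product: 10 1-(5-methylhex-4-en-1-yn-1-yl)-2,4-bis(methoxymethoxy)-3-prenylbenzene
Conditions: PdCl2(PPh3)2 (3 mol%), CuI (5 mol%), Et3N/THF, 40 °C
Reagents that add atoms: prenylacetylene 9, C#CCC=C(C)C
Why: Sonogashira coupling of an aryl iodide with a terminal alkyne. Mild amine base avoids isomerising the skipped enyne to an allene or conjugated enyne.

**Step 6**
Reactants: 11 5-bromoresorcinol; 2 MOMCl
Product: 12 1-bromo-3,5-bis(methoxymethoxy)benzene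
Conditions: NaH (2.2 equiv), THF/DMF, 0 °C→rt; MOMCl (2.3 equiv)
Reagents that add atoms: MOMCl, COCCl
Why: Same O-alkylation as step 1; the bromide is a masked phenol.

**Step 7**
Reactants: 12; 13 trimethyl borate; 14 hydrogen peroxide
Product: 15 3,5-bis(methoxymethoxy)phenol
Conditions: (i) n-BuLi, THF, –78 °C; B(OMe)3; (ii) 2 M NaOH, 30% H2O2, 0 °C→rt
Reagents that add atoms: B(OMe)3, COB(OC)OC (boron is not retained); H2O2, OO (supplies the phenolic O)
Why: Br–Li exchange, borylation, then oxidative C–B→C–O (Brown-type hydroxylation). MOM ethers are stable to base and peroxide.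

**Step 8**
Reactants: 15; 6 NIS
Product: 16 2-iodo-3,5-bis(methoxymethoxy)phenol
Conditions: NIS (1.0 equiv), MeCN, –20→0 °C, dark
Reagents that add atoms: NIS, O=C1CCC(=O)N1I
Why: Electrophilic iodination of an electronically equivalent triad of positions. The site ortho to OH and one OMOM is less hindered than C4 between the two OMOM groups, and OH···NIS hydrogen bonding favours ortho attack. This gives the 2-iodophenol needed for C4a and O1.

**Step 9 (key step)**
Reactants: 16; 10; 17 carbon monoxide
Product: 18 5,7-bis(methoxymethoxy)-2-[2,4-bis(methoxymethoxy)-3-prenylphenyl]-3-prenylchromen-4-one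
Conditions: Pd(PPh3)4 (5 mol%), Et3N (3 equiv), CO (10 atm), DMF, 90 °C, alkyne 1.5 equiv
Reagents that add atoms: carbon monoxide, [C-]#[O+]
Why: Proposed new method: oxidative addition of the hindered ArI, then CO insertion gives an aroyl-Pd species. Syn-carbopalladation of the aryl/alkyl alkyne puts the aroyl carbon on the prenyl-bearing carbon, and Pd on the aryl-bearing carbon, which is electronically and sterically preferred (as in Larock heteroannulation). Phenoxide C–O reductive elimination from the six-membered palladacycle closes the 2-aryl-3-prenylchromone. The closest known reactions are Pd-catalysed carbonylative annulations of o-iodophenols with alkynes (Torii/Larock type), and high CO pressure plus ortho-disubstitution of the aryl iodide should favour CO insertion before alkyne insertion (chromone, not coumarin or benzofuran). No stereocentre is formed.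

**Step 10**
Reactants: 18
Product: 19 Kuwanon T
Conditions: 3 M HCl, MeOH/THF (1:1), 45 °C, 4–6 h
Reagents that add atoms: none
Why: Acidolysis of the four aryl MOM acetals (including the chelated 5-OMOM) gives the free phenols. The mild, dilute acid and moderate temperature are chosen to avoid cyclising the 2′-OH onto the 3′-prenyl group (chromane formation); the product has no stereocentres to scramble.

## Self-check against the target
- **Structure:** Target SMILES CC(C)=CCc1c(O)ccc(-c2oc3cc(O)cc(O)c3c(=O)c2CC=C(C)C)c1O.
  - B ring: C1′ joined to C2, 2′-OH, 3′-prenyl between the two oxygens, 4′-OH. This matches 7, where prenyl sits between the OMOM groups and iodine is ortho to one of them.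
  - A ring: O1 from the phenol, C4a from the C–I carbon, C5-O ortho and C7-O para to C4a. This matches 16.
  - C-ring: C3 carries prenyl because the acyl carbon attaches to the prenyl-bearing alkyne carbon.
- **Atom accounting:** Each product follows from its reactants as written. Step 9 adds one CO, and the last product 19 is C25H26O6 (flavone C15 plus two C5 units).
- **Functional-group survival:** MOM ethers survive n-BuLi at 0 °C, NIS, Pd/Et3N/CO, NaOH/H2O2 and CuI. Prenyl alkenes are untouched by NIS in the presence of the electron-rich arene, and no hydrogenolysis or strong Lewis acid is used.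
- **Stereocentres:** None in the target, so none need to be set.

## Compound list
| No. | Name | SMILES | Role |
|---|---|---|---|
| 1 | Resorcinol | Oc1cccc(O)c1 | starting material |
| 2 | Chloromethyl methyl ether | COCCl | starting material (reagent) |
| 3 | 1,3-Bis(methoxymethoxy)benzene | COCOc1cccc(OCOC)c1 | intermediate |
| 4 | Prenyl bromide | CC(C)=CCBr | starting material (reagent) |
| 5 | 2-Prenyl-1,3-bis(methoxymethoxy)benzene | COCOc1cccc(OCOC)c1CC=C(C)C | intermediate |
| 6 | N-Iodosuccinimide | O=C1CCC(=O)N1I | starting material (reagent) |
| 7 | 1-Iodo-2,4-bis(MOMO)-3-prenylbenzene | COCOc1ccc(I)c(OCOC)c1CC=C(C)C | intermediate |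
| 8 | Ethynylmagnesium bromide | C#C[Mg]Br | starting material (reagent) |
| 9 | Prenylacetylene (5-methylhex-4-en-1-yne) | C#CCC=C(C)C | intermediate |
| 10 | 1-(5-Methylhex-4-en-1-ynyl)-2,4-bis(MOMO)-3-prenylbenzene | COCOc1ccc(C#CCC=C(C)C)c(OCOC)c1CC=C(C)C | intermediate |
| 11 | 5-Bromoresorcinol | Oc1cc(O)cc(Br)c1 | starting material |
| 12 | 1-Bromo-3,5-bis(MOMO)benzene | COCOc1cc(Br)cc(OCOC)c1 | intermediate |
| 13 | Trimethyl borate | COB(OC)OC | starting material (reagent) |
| 14 | Hydrogen peroxide | OO | starting material (reagent) |
| 15 | 3,5-Bis(MOMO)phenol | COCOc1cc(O)cc(OCOC)c1 | intermediate |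
| 16 | 2-Iodo-3,5-bis(MOMO)phenol | COCOc1cc(OCOC)c(I)c(O)c1 | intermediate |
| 17 | Carbon monoxide | [C-]#[O+] | starting material (reagent) |
| 18 | Tetra-MOM Kuwanon T | CC(C)=CCc1c(OCOC)ccc(-c2oc3cc(OCOC)cc(OCOC)c3c(=O)c2CC=C(C)C)c1OCOC | intermediate |
| 19 | Kuwanon T | CC(C)=CCc1c(O)ccc(-c2oc3cc(O)cc(O)c3c(=O)c2CC=C(C)C)c1O | target |

## Totals
Total steps: 10. Longest linear sequence: 6 (steps 1, 2, 3, 5, 9, 10).

## Three steps most likely to fail
1. **Step 9, carbonylative annulation.** Risks are coumarin or benzofuran formation, the wrong alkyne regiochemistry, and isomerisation of the skipped enyne.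
   - Fallback (different approach): Baker–Venkataraman sequence. Acylate 2-hydroxy-4,6-bis(MOMO)acetophenone with 2,4-bis(MOMO)-3-prenylbenzoyl chloride, rearrange to the 1,3-diketone, C-prenylate it with prenyl bromide, and cyclodehydrate. The B-ring acid is made by formylation or carboxylation of 5 followed by oxidation.
2. **Step 10, global MOM removal.** Risks are acid-induced chromane formation from the 2′-OH and 3′-prenyl pair, and prenyl hydration.
   - Fallback (different mechanism): non-acidic Fujioka deprotection. TESOTf/2,2′-bipyridine converts the aryl MOM ethers to pyridinium intermediates, which are then hydrolysed with water, leaving the prenyl groups untouched.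
3. **Step 8, iodination regiochemistry.** Iodination may go at C4 between the two OMOM groups instead of ortho to OH.
   - Fallback (different approach): convert 15 to its N,N-diethylcarbamate and do directed metalation with s-BuLi/TMEDA. The carbamate is the stronger directing group, so lithiation goes at C2, between carbamate and OMOM. Quench with I2, then remove the carbamate with LiAlH4 to give 16 regiospecifically.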